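## Retrosynthetic overview

1. The γ-lactone is the only ring and closes last. It closes as proposed for the lichen paraconic acids: the hydroxyl of a 2-(1-hydroxyalkyl)itaconyl unit attacks the activated acrylic carboxyl, and the second carboxyl stays free.
2. That seco-unit is cut at C2–C3 (aldol) into 15-oxohexadecanal and unprotected itaconic acid in activated form. Itaconic anhydride stands in for the acyl thioester, so the C–C bond, both stereocentres, the ring, the exo-methylene and the free CO2H all arise in one flask.
3. Stereocontrol: the anhydride ring locks an E(O) boron dienolate. A chair aldol on a chiral diazaborolidine gives the anti aldolate, which becomes the cis (allo) lactone after acyl transfer.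
4. 15-Oxohexadecanal comes from 16-hydroxyhexadecan-2-one, which comes from ω-pentadecalactone plus one methyl carbon.

Assumption: the facial bias of the (R,R)-diazaborolidine (re-face attack on RCHO in its ester anti-aldols) carries over to the anhydride dienolate; the (S,S)-controller is equally available.

## Route

**Step 1**
Reactants: 1 ω-pentadecalactone (oxacyclohexadecan-2-one)
Product: 3 16-hydroxyhexadecan-2-one, via Weinreb amide 2 (not isolated)
Conditions: MeNH(OMe)·HCl (1.3 equiv), MeMgCl (5 equiv), THF, −15 °C → rt; 1 M HCl
Reagents that add atoms: methylmagnesium chloride, C[Mg]Cl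
Why: One-pot Weinreb ketone synthesis, in which ClMgN(Me)OMe opens the lactone to amide 2 and the chelated tetrahedral adduct of 2 with MeMgCl survives until the quench, so addition stops at the methyl ketone; no stereocentre is formed.

**Step 2**
Reactants: 3 16-hydroxyhexadecan-2-one
Product: 4 15-oxohexadecanal
Conditions: TEMPO (10 mol %), PhI(OAc)2 (1.1 equiv), CH2Cl2, rt
Reagents that add atoms: none
Why: Oxoammonium (TEMPO/BAIB, Piancatelli–Margarita) oxidation takes the primary alcohol to the aldehyde under anhydrous, near-neutral conditions without over-oxidation, and the ketone is inert; no stereocentre is formed.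

**Step 3**
Reactants: 4 15-oxohexadecanal; 5 itaconic anhydride (3-methylideneoxolane-2,5-dione)
Product: 9 allo-pertusaric acid [(2S,3S)-4-methylidene-5-oxo-2-(14-oxopentadecyl)oxolane-3-carboxylic acid], via boron dienolate 6 (not isolated), via boron anti-aldolate 7 (not isolated), via hydroxy anhydride 8 (not isolated)
Conditions: (R,R)-TsNHCH(Ph)CH(Ph)NHTs (1.25 equiv), BBr3 (1.25 equiv), CH2Cl2, rt, evaporate; 5 (1.3 equiv), iPr2NEt (1.4 equiv), CH2Cl2, −78 °C, 1 h; 4 (1.0 equiv), −78 °C, 3 h; 1 M aq. citric acid/THF, 0 °C → rt
Reagents that add atoms: none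
Why: Proposed new method: soft enolisation (R2B–Br/iPr2NEt) of the doubly activated CH2 of 5 gives dienolate 6, whose ring fixes the E(O) geometry; 6 attacks only the aldehyde (ketones are inert to boron enolates at −78 °C) through its α-carbon in a six-membered Zimmerman–Traxler chair with the chain and the ring carbon both equatorial, which gives anti-aldolate 7 while the (R,R)-controller directs attack to the re face of 4, setting 2S and 3S together; after B–O hydrolysis the hydroxyl of 8 attacks the distal acrylic carbonyl (5-exo-trig acyl transfer, the biosynthetic lactonisation) without touching either stereocentre and releases the CO2H cis to the chain; the closest known reactions are the diazaborolidine (Corey-type) anti-aldol of tert-butyl esters, the α-selective aldol of boron dienolates, and the Fittig/Perkin-type anhydride–aldehyde aldol–lactonisation to paraconic acids.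

## Compound list

1 | ω-pentadecalactone (oxacyclohexadecan-2-one) | O=C1CCCCCCCCCCCCCCO1 | starting material
2 | 15-hydroxy-N-methoxy-N-methylpentadecanamide | CON(C)C(=O)CCCCCCCCCCCCCCO | intermediate
3 | 16-hydroxyhexadecan-2-one | CC(=O)CCCCCCCCCCCCCCO | intermediate
4 | 15-oxohexadecanal | CC(=O)CCCCCCCCCCCCCC=O | intermediate
5 | itaconic anhydride (3-methylideneoxolane-2,5-dione) | C=C1CC(=O)OC1=O | starting material
6 | 5-{[(4R,5R)-4,5-diphenyl-1,3-ditosyl-1,3,2-diazaborolidin-2-yl]oxy}-3-methylidenefuran-2(3H)-one | C=C1C=C(OB2N(S(=O)(=O)c3ccc(C)cc3)[C@H](c3ccccc3)[C@@H](c3ccccc3)N2S(=O)(=O)c2ccc(C)cc2)OC1=O | intermediate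
7 | O-[(4R,5R)-diazaborolidin-2-yl] aldolate of (3S)-3-[(1S)-1-hydroxy-15-oxohexadecyl]-4-methylideneoxolane-2,5-dione | C=C1C(=O)OC(=O)[C@@H]1[C@@H](OB2N(S(=O)(=O)c3ccc(C)cc3)[C@H](c3ccccc3)[C@@H](c3ccccc3)N2S(=O)(=O)c2ccc(C)cc2)CCCCCCCCCCCCCC(C)=O | intermediate
8 | (3S)-3-[(1S)-1-hydroxy-15-oxohexadecyl]-4-methylideneoxolane-2,5-dione | C=C1C(=O)OC(=O)[C@@H]1[C@@H](O)CCCCCCCCCCCCCC(C)=O | intermediate
9 | allo-pertusaric acid, (2S,3S)-4-methylidene-5-oxo-2-(14-oxopentadecyl)oxolane-3-carboxylic acid (chain and CO2H cis) | C=C1C(=O)O[C@@H](CCCCCCCCCCCCCC(C)=O)[C@H]1C(=O)O | target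

## Step count and risks

Total steps: 3. Longest linear sequence: 3 (1 → 3 → 4 → 9).

**Highest risk, step 3.** Dienolate 6 may oligomerise by Michael addition, react at the exocyclic γ-carbon, or give only modest ee.
- The fallback sets out from 4 and returns at 9. It replaces the unprotected tandem process with a protected, stepwise one.
- Itaconic acid is esterified with isobutene and catalytic H2SO4 to give di-tert-butyl itaconate F1.
- F1 is enolised with the (R,R)-bromoborane carrying 3,5-bis(trifluoromethyl)benzenesulfonyl groups and Et3N in toluene–hexane at −78 °C. This is the precedented E(O)-selective tert-butyl ester anti-aldol.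
- Addition to 4 gives di-tert-butyl (2S)-2-[(1S)-1-hydroxy-15-oxohexadecyl]-3-methylidenebutanedioate F2.
- TFA/CH2Cl2 (0 °C → rt) removes both tert-butyl groups. The liberated (2S)-2-[(1S)-1-hydroxy-15-oxohexadecyl]-3-methylidenebutanedioic acid F3 lactonises under these non-epimerising acidic conditions to 9.
- The cost is two more steps.

**Second, step 1.** If aminolysis of the macrolactone is slow, MeMgCl attacks 1 directly and over-adds to the tertiary alcohol.
- The fallback sets out from 1 and returns at 3. It uses carboxylate chemistry instead of an amide.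
- Compound 1 is saponified (KOH, aq. EtOH) to 15-hydroxypentadecanoic acid F4.
- The lithium salt of F4 takes up exactly one MeLi (3.5 equiv in total, THF, 0 °C, TMSCl then aqueous acid quench), because the gem-dialkoxide cannot collapse before work-up. This gives 3.

**Third, step 2.** Possible failures are over-oxidation, dimeric ester formation via the hemiacetal, and loss of the air-sensitive aldehyde.
- The fallback sets out from 3 and returns at 4. It replaces alcohol dehydrogenation by substitution followed by N-oxide oxidation.
- An Appel reaction (CBr4, PPh3, CH2Cl2) gives 16-bromohexadecan-2-one F5.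
- Anhydrous Me3NO in DMSO at rt (Ganem/Kornblum-type oxidation) converts F5 into 4. This oxidation cannot go beyond the aldehyde level.

## Further compounds

F1 | step 3 | di-tert-butyl itaconate (di-tert-butyl 2-methylidenebutanedioate) | C=C(CC(=O)OC(C)(C)C)C(=O)OC(C)(C)C
F2 | step 3 | di-tert-butyl (2S)-2-[(1S)-1-hydroxy-15-oxohexadecyl]-3-methylidenebutanedioate | C=C(C(=O)OC(C)(C)C)[C@H](C(=O)OC(C)(C)C)[C@@H](O)CCCCCCCCCCCCCC(C)=O
F3 | step 3 | (2S)-2-[(1S)-1-hydroxy-15-oxohexadecyl]-3-methylidenebutanedioic acid | C=C(C(=O)O)[C@H](C(=O)O)[C@@H](O)CCCCCCCCCCCCCC(C)=O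
F4 | step 1 | 15-hydroxypentadecanoic acid | OCCCCCCCCCCCCCCC(=O)O
F5 | step 2 | 16-bromohexadecan-2-one | CC(=O)CCCCCCCCCCCCCCBr
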